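**Plan**
Retrosynthesis: first the three benzyl-type groups (two ArO–CH2Ph, one acetal O–CH(CH3)Ph) and the two CH2OH groups (from CHO) are taken back. Then the seven-membered lactone is cut at its aryl–C(=O) bond (ring A) and its O–aryl bond (ring B), together with the neighbouring ring-B C–CHO bond, leaving a diaryl ether, CO2 and DMF. Last, the diaryl ether C–O bond is cut to two benzaldehydes.
Enabling feature: on ring B the carbon bearing the lactone oxygen lies between the carbon bearing the ether oxygen and the carbon bearing CH2OH. The lactone O and the CH2OH carbon are therefore neighbours that one aryne can take up, and the ether oxygen holds a ring-A carboxylate (ArLi + CO2) over the nearer aryne carbon only.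
Forward: ring A (from 3-fluoro-5-methylphenol) and ring B (from 2,5-dihydroxybenzoic acid) are each completed by directed metalation and formylation and joined by SNAr. The seven-membered lactone ring then closes in the CO2/aryne step, and the five-membered lactol ring closes on acid unmasking.
Stereochemistry: the only stereocentre (lactol carbon, S) is fixed as its (S)-1-phenylethyl acetal, whose two epimers are separated (the unwanted one is re-equilibrated). The final hydrogenolysis breaks the O–CH(CH3)Ph bond, not a bond at the stereocentre.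

Key step: step 12

Remark: the lactol carbon of a 3-hydroxyphthalide can epimerise by ring–chain tautomerism; it is assumed that the target keeps its configuration when set free under neutral conditions in the last step and isolated cold without acid or base.

**Step 1**
Reactants: 1 3-fluoro-5-methylphenol
Product: 2 3-fluoro-4-iodo-5-methylphenol
Conditions: N-iodosuccinimide, cat. CF3CO2H, MeCN, 0 °C to rt
Reagents that add atoms: N-iodosuccinimide, O=C1CCC(=O)N1I
Why: Electrophilic aromatic iodination of a phenol should go para to the hydroxyl group, here the open position between F and CH3.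

**Step 2**
Reactants: 2 3-fluoro-4-iodo-5-methylphenol
Product: 3 1-(benzyloxy)-3-fluoro-4-iodo-5-methylbenzene
Conditions: BnBr, K2CO3, acetone, reflux
Reagents that add atoms: benzyl bromide, BrCc1ccccc1
Why: Williamson ether synthesis on the phenoxide.

**Step 3**
Reactants: 3 1-(benzyloxy)-3-fluoro-4-iodo-5-methylbenzene
Product: 4 6-(benzyloxy)-2-fluoro-3-iodo-4-methylbenzaldehyde
Conditions: LiN(iPr)2, THF, −78 °C; then DMF, −78 to 0 °C; H2O
Reagents that add atoms: N,N-dimethylformamide, CN(C)C=O
Why: Directed ortho-lithiation at the one C–H flanked by fluorine and the benzyloxy group (the most acidic ring proton; the amide base does not exchange the iodide), followed by formylation with DMF.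

**Step 4**
Reactants: 5 2,5-dihydroxybenzoic acid
Product: 6 tert-butyl 2,5-dihydroxybenzoate
Conditions: Me2NCH(OtBu)2, toluene, 80 °C
Reagents that add atoms: N,N-dimethylformamide di-tert-butyl acetal, CN(C)C(OC(C)(C)C)OC(C)(C)C
Why: Esterification of a carboxylic acid with a formamide acetal, which alkylates the acid and leaves the phenols free.

**Step 5**
Reactants: 6 tert-butyl 2,5-dihydroxybenzoate
Product: 7 tert-butyl 5-(allyloxy)-2-hydroxybenzoate
Conditions: allyl bromide (1.05 equiv), K2CO3, acetone, reflux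
Reagents that add atoms: allyl bromide, C=CCBr
Why: Williamson etherification selective for the 5-hydroxyl, because the 2-hydroxyl is hydrogen-bonded to the ester carbonyl and much less nucleophilic.

**Step 6**
Reactants: 7 tert-butyl 5-(allyloxy)-2-hydroxybenzoate
Product: 8 tert-butyl 5-(allyloxy)-2-(benzyloxy)benzoate
Conditions: BnBr, K2CO3, DMF, 60 °C
Reagents that add atoms: benzyl bromide, BrCc1ccccc1
Why: Williamson benzylation of the remaining chelated phenol under more forcing conditions.

**Step 7**
Reactants: 8 tert-butyl 5-(allyloxy)-2-(benzyloxy)benzoate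
Product: 9 tert-butyl 3-(allyloxy)-6-(benzyloxy)-2-formylbenzoate
Conditions: Mg(TMP)2·2LiCl (TMP = 2,2,6,6-tetramethylpiperidide), THF, 0 °C to rt; then DMF, −20 °C to rt; H2O
Reagents that add atoms: N,N-dimethylformamide, CN(C)C=O
Why: Directed ortho-magnesiation with a hindered magnesium amide at the only C–H flanked by the ester and an alkoxy group, then formylation with DMF; the magnesium amide tolerates the ester.

**Step 8**
Reactants: 9 tert-butyl 3-(allyloxy)-6-(benzyloxy)-2-formylbenzoate
Product: 10 tert-butyl 6-(benzyloxy)-2-formyl-3-hydroxybenzoate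
Conditions: Pd(PPh3)4 (cat.), morpholine, THF, rt
Reagents that add atoms: none
Why: Palladium-catalysed deallylation (Tsuji–Trost type, morpholine as allyl acceptor) should free the phenol without touching the benzyl ether, the ester or the aldehyde.

**Step 9**
Reactants: 10 tert-butyl 6-(benzyloxy)-2-formyl-3-hydroxybenzoate
Product: 11 tert-butyl 6-(benzyloxy)-4-chloro-2-formyl-3-hydroxybenzoate
Conditions: N-chlorosuccinimide, cat. iPr2NH, CH2Cl2, 0 °C to rt
Reagents that add atoms: N-chlorosuccinimide, O=C1CCC(=O)N1Cl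
Why: Electrophilic ortho-chlorination of a phenol; the para position carries OBn and the other ortho position the formyl group, so only one site next to the hydroxyl is open.

**Step 10**
Reactants: 11 tert-butyl 6-(benzyloxy)-4-chloro-2-formyl-3-hydroxybenzoate, 4 6-(benzyloxy)-2-fluoro-3-iodo-4-methylbenzaldehyde
Product: 12 tert-butyl 6-(benzyloxy)-3-[3-(benzyloxy)-2-formyl-6-iodo-5-methylphenoxy]-4-chloro-2-formylbenzoate
Conditions: Cs2CO3, DMF, 90 °C
Reagents that add atoms: none
Why: Nucleophilic aromatic substitution (SNAr) of the fluoride of 4, activated by its ortho-formyl group, by the phenoxide of 11.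

**Step 11**
Reactants: 12 tert-butyl 6-(benzyloxy)-3-[3-(benzyloxy)-2-formyl-6-iodo-5-methylphenoxy]-4-chloro-2-formylbenzoate
Product: 13 tert-butyl 6-(benzyloxy)-3-[3-(benzyloxy)-2-(1,3-dioxolan-2-yl)-6-iodo-5-methylphenoxy]-4-chloro-2-(1,3-dioxolan-2-yl)benzoate
Conditions: Me3SiOCH2CH2OSiMe3, cat. Me3SiOSO2CF3, CH2Cl2, −78 to −20 °C
Reagents that add atoms: 1,2-bis(trimethylsilyloxy)ethane, C[Si](C)(C)OCCO[Si](C)(C)C
Why: Noyori acetalisation should mask both hindered aldehydes as dioxolanes under conditions that spare the tert-butyl ester.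

**Step 12**
Reactants: 13 tert-butyl 6-(benzyloxy)-3-[3-(benzyloxy)-2-(1,3-dioxolan-2-yl)-6-iodo-5-methylphenoxy]-4-chloro-2-(1,3-dioxolan-2-yl)benzoate, 14 carbon dioxide
Product: 19 tert-butyl 3,8-bis(benzyloxy)-4,6-bis(1,3-dioxolan-2-yl)-9-formyl-1-methyl-11-oxo-11H-dibenzo[b,e][1,4]dioxepine-7-carboxylate, via ring-A aryllithium 15 (not isolated), via lithium carboxylate 16 (not isolated), via aryne 17 (not isolated), via lactone aryllithium 18 (not isolated)
Conditions: n-BuLi (1.05 equiv), THF, −78 °C, 5 min; CO2 (dry gas), −78 to −20 °C; argon purge; LiTMP (lithium 2,2,6,6-tetramethylpiperidide, 1.3 equiv), −78 to −45 °C; DMF, −78 °C to rt; H2O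
Reagents that add atoms: N,N-dimethylformamide, CN(C)C=O
Why: Proposed new method: iodine–lithium exchange at the ring-A carbon between CH3 and the ether oxygen gives aryllithium 15, which adds to CO2 to give lithium carboxylate 16; LiTMP then removes the one acidic ring-B proton (between Cl and OBn), LiCl is lost to give aryne 17, the tethered carboxylate oxygen adds to the aryne carbon next to the ether oxygen, and the aryllithium 18 left on the neighbouring carbon is formylated by DMF, so that the aryl–CO2 bond, the O–aryl bond and the C–CHO bond are made in one flask. The closest known reaction types are the ring closure of a tethered nucleophile onto an aryne generated with a lithium amide (Bunnett-type aryne cyclisation), the O-arylation of carboxylates by arynes and three-component aryne couplings in which the aryl anion is caught by a carbon electrophile; new is that the internal nucleophile is a carboxylate made from CO2 in the same operation. The seven-membered lactone ring closes by in-plane attack of the carboxylate oxygen on the proximal aryne carbon (7-exo-dig). No stereocentre is formed. Three selectivities are needed: exchange only at iodine (the aryl chloride, the tert-butyl ester and the acetals should not react with n-BuLi at −78 °C within minutes), carboxylation before aryne formation (the amide base is added only after CO2 has been purged, because free aryllithium 15 would add to the aryne to give a dibenzofuran), and C–O bond formation at the aryne carbon beside the ether oxygen (only this carbon can be reached through the diaryl ether tether, the other would need a meta-bridged ring, and both aryne carbons have an oxygen-bearing neighbour so that neither is electronically preferred). Aryllithium 18 is flanked by OBn and the new acyloxy group, which stabilise it, and an anionic Fries shift is not possible because the lactone ring holds the carbonyl carbon on the far side of the C–O bond.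

**Step 13**
Reactants: 19 tert-butyl 3,8-bis(benzyloxy)-4,6-bis(1,3-dioxolan-2-yl)-9-formyl-1-methyl-11-oxo-11H-dibenzo[b,e][1,4]dioxepine-7-carboxylate
Product: 20 4,10-bis(benzyloxy)-1-hydroxy-8-methyl-3,7-dioxo-1,3-dihydro-7H-isobenzofuro[4,5-b][1,4]benzodioxepine-5,11-dicarbaldehyde (both epimers at C1)
Conditions: CF3CO2H–CH2Cl2–H2O, 0 °C to rt
Reagents that add atoms: water, O
Why: Acidolysis should cleave the tert-butyl ester (loss of isobutene) and hydrolyse both dioxolanes, and the freed 2-formylbenzoic acid closes to the five-membered lactol by ring–chain tautomerism (5-exo-trig addition of the carboxyl O–H to the aldehyde), formed as both epimers.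

**Step 14**
Reactants: 20 lactol dialdehyde (both epimers), 21 (S)-1-phenylethanol
Product: 22 (1S)-4,10-bis(benzyloxy)-8-methyl-3,7-dioxo-1-[(1S)-1-phenylethoxy]-1,3-dihydro-7H-isobenzofuro[4,5-b][1,4]benzodioxepine-5,11-dicarbaldehyde
Conditions: camphorsulfonic acid (cat.), 4 Å molecular sieves, CH2Cl2, 35 °C; chromatographic separation of the two acetal epimers
Reagents that add atoms: none
Why: Acid-catalysed acetalisation of the lactol (pseudo-acid esterification) with the chiral alcohol under equilibrating conditions should give two acetal epimers that are diastereomers and separable; the (1S) epimer is kept and the other is re-equilibrated under the same conditions, so the stereocentre is set by this auxiliary-based separation.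

**Step 15**
Reactants: 22 (1S)-acetal dialdehyde
Product: 23 (1S)-4,10-bis(benzyloxy)-5,11-bis(hydroxymethyl)-8-methyl-1-[(1S)-1-phenylethoxy]-1H-isobenzofuro[4,5-b][1,4]benzodioxepine-3,7-dione
Conditions: NaBH4, THF–MeOH (10:1), −40 to −20 °C
Reagents that add atoms: none
Why: Chemoselective borohydride reduction of the two aryl aldehydes at low temperature, the lactone acetal and the sterically shielded seven-membered lactone being much less electrophilic.

**Step 16**
Reactants: 23 (1S)-acetal diol
Product: 24 (1S)-1,4,10-trihydroxy-5,11-bis(hydroxymethyl)-8-methyl-1H-isobenzofuro[4,5-b][1,4]benzodioxepine-3,7-dione (target)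
Conditions: H2 (1 atm), 10% Pd/C, EtOAc, rt, stopped after uptake of 3 equiv
Reagents that add atoms: none
Why: Hydrogenolysis of the two aryl benzyl ethers and of the O–CH(CH3)Ph bond of the acetal should free the phenols and the lactol, and since no bond at the stereocentre is broken the (S) configuration is retained.

**Compound list**
1 | 3-fluoro-5-methylphenol | Cc1cc(O)cc(F)c1 | starting material
2 | 3-fluoro-4-iodo-5-methylphenol | Cc1cc(O)cc(F)c1I | intermediate
3 | 1-(benzyloxy)-3-fluoro-4-iodo-5-methylbenzene | Cc1cc(OCc2ccccc2)cc(F)c1I | intermediate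
4 | 6-(benzyloxy)-2-fluoro-3-iodo-4-methylbenzaldehyde | Cc1cc(OCc2ccccc2)c(C=O)c(F)c1I | intermediate
5 | 2,5-dihydroxybenzoic acid | O=C(O)c1cc(O)ccc1O | starting material
6 | tert-butyl 2,5-dihydroxybenzoate | CC(C)(C)OC(=O)c1cc(O)ccc1O | intermediate
7 | tert-butyl 5-(allyloxy)-2-hydroxybenzoate | CC(C)(C)OC(=O)c1cc(OCC=C)ccc1O | intermediate
8 | tert-butyl 5-(allyloxy)-2-(benzyloxy)benzoate | CC(C)(C)OC(=O)c1cc(OCC=C)ccc1OCc1ccccc1 | intermediate
9 | tert-butyl 3-(allyloxy)-6-(benzyloxy)-2-formylbenzoate | CC(C)(C)OC(=O)c1c(C=O)c(OCC=C)ccc1OCc1ccccc1 | intermediate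
10 | tert-butyl 6-(benzyloxy)-2-formyl-3-hydroxybenzoate | CC(C)(C)OC(=O)c1c(C=O)c(O)ccc1OCc1ccccc1 | intermediate
11 | tert-butyl 6-(benzyloxy)-4-chloro-2-formyl-3-hydroxybenzoate | CC(C)(C)OC(=O)c1c(C=O)c(O)c(Cl)cc1OCc1ccccc1 | intermediate
12 | tert-butyl 6-(benzyloxy)-3-[3-(benzyloxy)-2-formyl-6-iodo-5-methylphenoxy]-4-chloro-2-formylbenzoate | Cc1cc(OCc2ccccc2)c(C=O)c(Oc2c(Cl)cc(OCc3ccccc3)c(C(=O)OC(C)(C)C)c2C=O)c1I | intermediate
13 | tert-butyl 6-(benzyloxy)-3-[3-(benzyloxy)-2-(1,3-dioxolan-2-yl)-6-iodo-5-methylphenoxy]-4-chloro-2-(1,3-dioxolan-2-yl)benzoate | Cc1cc(OCc2ccccc2)c(C3OCCO3)c(Oc4c(Cl)cc(OCc5ccccc5)c(C(=O)OC(C)(C)C)c4C6OCCO6)c1I | intermediate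
14 | carbon dioxide | O=C=O | starting material
15 | ring-A aryllithium: tert-butyl 6-(benzyloxy)-3-[3-(benzyloxy)-2-(1,3-dioxolan-2-yl)-6-lithio-5-methylphenoxy]-4-chloro-2-(1,3-dioxolan-2-yl)benzoate | Cc1cc(OCc2ccccc2)c(C3OCCO3)c(Oc4c(Cl)cc(OCc5ccccc5)c(C(=O)OC(C)(C)C)c4C6OCCO6)c1[Li] | intermediate
16 | lithium 4-(benzyloxy)-2-[4-(benzyloxy)-3-(tert-butoxycarbonyl)-6-chloro-2-(1,3-dioxolan-2-yl)phenoxy]-3-(1,3-dioxolan-2-yl)-6-methylbenzoate | Cc1cc(OCc2ccccc2)c(C3OCCO3)c(Oc4c(Cl)cc(OCc5ccccc5)c(C(=O)OC(C)(C)C)c4C6OCCO6)c1C(=O)O[Li] | intermediate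
17 | aryne: lithium 4-(benzyloxy)-2-{[4-(benzyloxy)-3-(tert-butoxycarbonyl)-2-(1,3-dioxolan-2-yl)-5,6-didehydrophenyl]oxy}-3-(1,3-dioxolan-2-yl)-6-methylbenzoate | Cc1cc(OCc2ccccc2)c(C3OCCO3)c(OC4=C(C6OCCO6)C(C(=O)OC(C)(C)C)=C(OCc5ccccc5)C#C4)c1C(=O)O[Li] | intermediate
18 | lactone aryllithium: tert-butyl 3,8-bis(benzyloxy)-4,6-bis(1,3-dioxolan-2-yl)-9-lithio-1-methyl-11-oxo-11H-dibenzo[b,e][1,4]dioxepine-7-carboxylate | Cc1cc(OCc3ccccc3)c(C4OCCO4)c2c1C(=O)Oc1c([Li])c(OCc5ccccc5)c(C(=O)OC(C)(C)C)c(C6OCCO6)c1O2 | intermediate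
19 | tert-butyl 3,8-bis(benzyloxy)-4,6-bis(1,3-dioxolan-2-yl)-9-formyl-1-methyl-11-oxo-11H-dibenzo[b,e][1,4]dioxepine-7-carboxylate | Cc1cc(OCc3ccccc3)c(C4OCCO4)c2c1C(=O)Oc1c(C=O)c(OCc5ccccc5)c(C(=O)OC(C)(C)C)c(C6OCCO6)c1O2 | intermediate
20 | 4,10-bis(benzyloxy)-1-hydroxy-8-methyl-3,7-dioxo-1,3-dihydro-7H-isobenzofuro[4,5-b][1,4]benzodioxepine-5,11-dicarbaldehyde (both epimers at C1) | Cc1cc(OCc3ccccc3)c(C=O)c2c1C(=O)Oc1c(C=O)c(OCc4ccccc4)c3c(c1O2)C(O)OC3=O | intermediate
21 | (S)-1-phenylethanol | C[C@H](O)c1ccccc1 | starting material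
22 | (1S)-4,10-bis(benzyloxy)-8-methyl-3,7-dioxo-1-[(1S)-1-phenylethoxy]-1,3-dihydro-7H-isobenzofuro[4,5-b][1,4]benzodioxepine-5,11-dicarbaldehyde | Cc1cc(OCc3ccccc3)c(C=O)c2c1C(=O)Oc1c(C=O)c(OCc4ccccc4)c3c(c1O2)[C@@H](O[C@@H](C)c5ccccc5)OC3=O | intermediate
23 | (1S)-4,10-bis(benzyloxy)-5,11-bis(hydroxymethyl)-8-methyl-1-[(1S)-1-phenylethoxy]-1H-isobenzofuro[4,5-b][1,4]benzodioxepine-3,7-dione | Cc1cc(OCc3ccccc3)c(CO)c2c1C(=O)Oc1c(CO)c(OCc4ccccc4)c3c(c1O2)[C@@H](O[C@@H](C)c5ccccc5)OC3=O | intermediate
24 | (1S)-1,4,10-trihydroxy-5,11-bis(hydroxymethyl)-8-methyl-1H-isobenzofuro[4,5-b][1,4]benzodioxepine-3,7-dione | Cc1cc(O)c(CO)c2c1C(=O)Oc1c(CO)c(O)c3c(c1O2)[C@@H](O)OC3=O | target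

**Step count and risks**
Total: 16 steps. Longest linear sequence: 13 steps (steps 4 to 16, from 2,5-dihydroxybenzoic acid); the ring-A branch (steps 1 to 3) joins at step 10.

Steps most likely to fail:

1. Step 12 (Proposed new method). Possible failures: capture of the aryne by the amide base or by the neighbouring dioxolane oxygen instead of the carboxylate, incomplete carboxylation before the base is added, or loss of aryllithium 18 by attack on an ester before formylation. Fallback with known chemistry, from 13 back to 19: exchange and carboxylation as before with isolation would give the carboxylic acid F1. Palladium-catalysed hydroxylation of the aryl chloride (Pd2(dba)3, tBuXPhos, KOH, dioxane–water) would give the hydroxy acid F2. Lactonisation with DCC and DMAP, the usual closure of this seven-membered ring from a hydroxy acid, would give the lactone F3, which lacks the formyl group. Ortho-lithiation between the acyloxy and benzyloxy groups with LiTMP and quenching with DMF would then return to 19.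

2. Step 10. Possible failure: slow substitution between a weakly nucleophilic, doubly ortho-substituted phenoxide and a fluoride crowded by the neighbouring iodine, with decomposition of the aldehydes on long heating. Fallback, from 1 and 11 back to 12: the iodine is brought in after the coupling. Benzylation of 1 would give the benzyl ether F4, ortho-lithiation and formylation (LiN(iPr)2, DMF) the aldehyde F5, and SNAr with 11 the iodine-free diaryl ether F6. Electrophilic iodination of ring A para to its benzyloxy group (N-iodosuccinimide, cat. CF3SO3H) would then give 12.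

3. Step 16. Possible failure: over-reduction (hydrogenolysis of the two benzylic C–OH bonds) and epimerisation of the freed lactol during a long hydrogenolysis. Fallback, from 20 back to 24, without hydrogenolysis: the aryl benzyl ethers are removed before any benzylic alcohol exists (BCl3, pentamethylbenzene, CH2Cl2, −78 °C) to give the phenolic lactol dialdehyde F7. Acetalisation with the photolabile (S)-1-(2-nitrophenyl)ethanol (C[C@H](O)c1ccccc1[N+](=O)[O-]), with separation of the epimers as in step 14, would give the (1S)-acetal F8, and NaBH4 reduction the diol F9. Irradiation at 365 nm cleaves the nitrobenzylic C–O bond, not a bond at the stereocentre, and would give 24.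

**Further compounds**
F1 | step 12 | 4-(benzyloxy)-2-[4-(benzyloxy)-3-(tert-butoxycarbonyl)-6-chloro-2-(1,3-dioxolan-2-yl)phenoxy]-3-(1,3-dioxolan-2-yl)-6-methylbenzoic acid | Cc1cc(OCc2ccccc2)c(C3OCCO3)c(Oc4c(Cl)cc(OCc5ccccc5)c(C(=O)OC(C)(C)C)c4C6OCCO6)c1C(=O)O
F2 | step 12 | 4-(benzyloxy)-2-[4-(benzyloxy)-3-(tert-butoxycarbonyl)-2-(1,3-dioxolan-2-yl)-6-hydroxyphenoxy]-3-(1,3-dioxolan-2-yl)-6-methylbenzoic acid | Cc1cc(OCc2ccccc2)c(C3OCCO3)c(Oc4c(O)cc(OCc5ccccc5)c(C(=O)OC(C)(C)C)c4C6OCCO6)c1C(=O)O
F3 | step 12 | tert-butyl 3,8-bis(benzyloxy)-4,6-bis(1,3-dioxolan-2-yl)-1-methyl-11-oxo-11H-dibenzo[b,e][1,4]dioxepine-7-carboxylate | Cc1cc(OCc3ccccc3)c(C4OCCO4)c2c1C(=O)Oc1cc(OCc5ccccc5)c(C(=O)OC(C)(C)C)c(C6OCCO6)c1O2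
F4 | step 10 | 1-(benzyloxy)-3-fluoro-5-methylbenzene | Cc1cc(OCc2ccccc2)cc(F)c1
F5 | step 10 | 2-(benzyloxy)-6-fluoro-4-methylbenzaldehyde | Cc1cc(OCc2ccccc2)c(C=O)c(F)c1
F6 | step 10 | tert-butyl 6-(benzyloxy)-3-[3-(benzyloxy)-2-formyl-5-methylphenoxy]-4-chloro-2-formylbenzoate | Cc1cc(OCc2ccccc2)c(C=O)c(Oc2c(Cl)cc(OCc3ccccc3)c(C(=O)OC(C)(C)C)c2C=O)c1
F7 | step 16 | 1,4,10-trihydroxy-8-methyl-3,7-dioxo-1,3-dihydro-7H-isobenzofuro[4,5-b][1,4]benzodioxepine-5,11-dicarbaldehyde (both epimers at C1) | Cc1cc(O)c(C=O)c2c1C(=O)Oc1c(C=O)c(O)c3c(c1O2)C(O)OC3=O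
F8 | step 16 | (1S)-4,10-dihydroxy-8-methyl-1-[(1S)-1-(2-nitrophenyl)ethoxy]-3,7-dioxo-1,3-dihydro-7H-isobenzofuro[4,5-b][1,4]benzodioxepine-5,11-dicarbaldehyde | Cc1cc(O)c(C=O)c2c1C(=O)Oc1c(C=O)c(O)c3c(c1O2)[C@@H](O[C@@H](C)c4ccccc4[N+](=O)[O-])OC3=O
F9 | step 16 | (1S)-4,10-dihydroxy-5,11-bis(hydroxymethyl)-8-methyl-1-[(1S)-1-(2-nitrophenyl)ethoxy]-1H-isobenzofuro[4,5-b][1,4]benzodioxepine-3,7-dione | Cc1cc(O)c(CO)c2c1C(=O)Oc1c(CO)c(O)c3c(c1O2)[C@@H](O[C@@H](C)c4ccccc4[N+](=O)[O-])OC3=O
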